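**Plan**
- Cuts: the C8–CH2 bond of the prenyl group is traced back through two [3,3] shifts to an O5–CH2 prenyl ether, so the free 5-OH is the footprint of the prenyl group. Next come O1–C2 and C3–OH of the pyranone (oxidative cyclisation of a 2'-hydroxychalcone), then Cα=Cβ (aldol), then the O–prenyl bond of a symmetric 2,6-dihydroxy ketone.
- Forward: ring A is bought and desymmetrised by one O-prenylation, ring B is attached by aldol condensation, and ring C closes through the only free phenol. The prenyl group is then relayed O5 → C6 → C8 on the complete flavonol through a dearomatised ring A, and both MOM groups are removed last.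
- Enabling feature: on ring A, O5 is ortho to C6–H and para to C8–H (C8 lies between O1 and the 7-OMe), and the C4 carbonyl of ring C is peri to O5, so O4/O5 form a bidentate site for a lanthanide Lewis acid. One prenyl ether thus serves as protecting group for O5, as regiochemical lock for ring C closure and as latent C8 substituent.
- A ketone C-prenylated first could close ring C through either phenol (6- or 8-prenyl). The relay avoids this and, as in the biosynthesis, brings the prenyl group to C8 only after the flavonoid skeleton is complete.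
- Stereochemistry: none to set; sp3 centres occur only in transient racemic intermediates and are erased on aromatisation.

Key step: step 5

Remark: the target has no stereocentre and no stereogenic double bond, so the "single enantiomer" asked for is the achiral compound itself.
Remark: the acetophenone, prenyl bromide and 4-(methoxymethoxy)benzaldehyde are taken as catalogue compounds.

**Step 1**
Reactants: 1 1-(2,6-dihydroxy-4-methoxyphenyl)ethanone; 2 1-bromo-3-methylbut-2-ene (prenyl bromide)
Product: 3 1-[2-hydroxy-4-methoxy-6-(3-methylbut-2-enyloxy)phenyl]ethanone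
Conditions: 2 (1.05 equiv), K2CO3 (1.5 equiv), acetone, 50 °C
Reagents that add atoms: none
Why: Williamson etherification of one of two equivalent phenols should stop at the mono-ether, because the remaining OH is locked in a hydrogen bond to the acetyl C=O and is much less acidic, while weak base in an aprotic solvent favours O- over C-alkylation.

**Step 2**
Reactants: 3 1-[2-hydroxy-4-methoxy-6-(3-methylbut-2-enyloxy)phenyl]ethanone; 4 4-(methoxymethoxy)benzaldehyde
Product: 5 (E)-1-[2-hydroxy-4-methoxy-6-(3-methylbut-2-enyloxy)phenyl]-3-[4-(methoxymethoxy)phenyl]prop-2-en-1-one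
Conditions: KOH (50% aq.), EtOH, 0 °C → rt; aq. NH4Cl
Reagents that add atoms: none
Why: Claisen–Schmidt aldol condensation of the methyl ketone with a non-enolisable aldehyde, followed by E1cB dehydration, should give the conjugated (E)-enone; the MOM and prenyl ethers are stable to base.

**Step 3**
Reactants: 5 (E)-1-[2-hydroxy-4-methoxy-6-(3-methylbut-2-enyloxy)phenyl]-3-[4-(methoxymethoxy)phenyl]prop-2-en-1-one
Product: 7 3-hydroxy-7-methoxy-2-[4-(methoxymethoxy)phenyl]-5-(3-methylbut-2-enyloxy)-4H-chromen-4-one, via trans-dihydroflavonol 6 (not isolated)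
Conditions: H2O2 (30% aq.), NaOH (aq.), MeOH/THF, 0 °C → rt; aq. NH4Cl
Reagents that add atoms: hydrogen peroxide, OO
Why: Algar–Flynn–Oyamada oxidation, in which hydroperoxide attacks the enone, the single free phenoxide closes the pyranone by 6-endo attack at the benzylic β-carbon (favoured by the 4-alkoxy ring B) and 6 is dehydrogenated in situ; nucleophilic HOO− should leave the isolated trisubstituted alkene untouched, and with only one free phenol the prenyloxy group can only end at C5.

**Step 4**
Reactants: 7 3-hydroxy-7-methoxy-2-[4-(methoxymethoxy)phenyl]-5-(3-methylbut-2-enyloxy)-4H-chromen-4-one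
Product: 8 7-methoxy-3-(methoxymethoxy)-2-[4-(methoxymethoxy)phenyl]-5-(3-methylbut-2-enyloxy)-4H-chromen-4-one
Conditions: MOMCl, i-Pr2NEt, CH2Cl2, 0 °C → rt
Reagents that add atoms: chloromethyl methyl ether (MOMCl), COCCl
Why: O-alkylation of the only free (enolic) hydroxyl masks the 3-OH/4-C=O chelating site, which would otherwise sequester the lanthanide catalyst of step 5, and gives a second MOM ether that falls together with the first at the end.

**Step 5**
Reactants: 8 7-methoxy-3-(methoxymethoxy)-2-[4-(methoxymethoxy)phenyl]-5-(3-methylbut-2-enyloxy)-4H-chromen-4-one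
Product: 11 5-hydroxy-7-methoxy-3-(methoxymethoxy)-2-[4-(methoxymethoxy)phenyl]-8-(3-methylbut-2-enyl)-4H-chromen-4-one, via C6 reverse-prenyl dienone 9 (not isolated), via C8-prenyl dienone 10 (not isolated)
Conditions: Eu(fod)3 (10 mol%), NaHCO3, PhCl, 85 °C, Ar
Reagents that add atoms: none
Why: Eu(III) should bind the peri pair O5/C4=O and so activate the aryl prenyl ether for an aromatic Claisen [3,3] shift that delivers the tertiary prenyl carbon to C6, the only ortho carbon bearing hydrogen, giving the dearomatised dienone 9. A Cope [3,3] shift across C6–C7=C8 then moves the allyl unit to C8 with a second allylic inversion, which restores the linear prenyl group (dienone 10), and enolisation gives phenol 11, whose 5-OH is hydrogen-bonded to C4=O. The closest known reaction type is the europium(III)-catalysed para-Claisen–Cope rearrangement of 5-O-prenyl flavanones and flavonols. No ring is closed and no stereocentre remains, since the sp3 centres at C6 of 9 and C8 of 10 are racemic and are erased by aromatisation. The step needs para (C8-prenyl) over ortho selectivity (the 6-(1,1-dimethylallyl) isomer from early enolisation of 9) and no ionisation of the allylic C–O bond. The Cope shift should win because it relieves the strain of a tertiary group wedged between C5=O and the 7-OMe, while NaHCO3 removes adventitious acid that would catalyse enolisation of 9 or ether cleavage.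

**Step 6**
Reactants: 11 5-hydroxy-7-methoxy-3-(methoxymethoxy)-2-[4-(methoxymethoxy)phenyl]-8-(3-methylbut-2-enyl)-4H-chromen-4-one
Product: 12 isoanhydroicaritin (3,5-dihydroxy-2-(4-hydroxyphenyl)-7-methoxy-8-(3-methylbut-2-enyl)-4H-chromen-4-one)
Conditions: HCl (3 M in MeOH), 50 °C
Reagents that add atoms: none
Why: acid-catalysed transacetalisation to methanol should cleave both MOM ethers; the C8-prenyl group has no free ortho hydroxyl (C7 carries OMe, C8a the ring oxygen), so acid-induced chroman formation cannot occur, and the aryl methyl ether is inert.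

**Compound list**
1 | 1-(2,6-dihydroxy-4-methoxyphenyl)ethanone | CC(=O)c1c(O)cc(OC)cc1O | starting material
2 | 1-bromo-3-methylbut-2-ene (prenyl bromide) | CC(C)=CCBr | starting material
3 | 1-[2-hydroxy-4-methoxy-6-(3-methylbut-2-enyloxy)phenyl]ethanone | CC(=O)c1c(O)cc(OC)cc1OCC=C(C)C | intermediate
4 | 4-(methoxymethoxy)benzaldehyde | COCOc1ccc(C=O)cc1 | starting material
5 | (E)-1-[2-hydroxy-4-methoxy-6-(3-methylbut-2-enyloxy)phenyl]-3-[4-(methoxymethoxy)phenyl]prop-2-en-1-one | COCOc1ccc(/C=C/C(=O)c2c(O)cc(OC)cc2OCC=C(C)C)cc1 | intermediate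
6 | trans-3-hydroxy-7-methoxy-2-[4-(methoxymethoxy)phenyl]-5-(3-methylbut-2-enyloxy)chroman-4-one (racemic; 2R,3R enantiomer drawn; not isolated) | COCOc1ccc(cc1)[C@@H]1[C@H](C(=O)c2c(OCC=C(C)C)cc(OC)cc2O1)O | intermediate
7 | 3-hydroxy-7-methoxy-2-[4-(methoxymethoxy)phenyl]-5-(3-methylbut-2-enyloxy)-4H-chromen-4-one | COCOc1ccc(cc1)-c1oc2cc(OC)cc(OCC=C(C)C)c2c(=O)c1O | intermediate
8 | 7-methoxy-3-(methoxymethoxy)-2-[4-(methoxymethoxy)phenyl]-5-(3-methylbut-2-enyloxy)-4H-chromen-4-one | COCOc1ccc(cc1)-c1oc2cc(OC)cc(OCC=C(C)C)c2c(=O)c1OCOC | intermediate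
9 | 7-methoxy-3-(methoxymethoxy)-2-[4-(methoxymethoxy)phenyl]-6-(2-methylbut-3-en-2-yl)-6H-chromene-4,5-dione (racemic; not isolated) | COCOc1ccc(cc1)C1=C(OCOC)C(=O)C2=C(O1)C=C(OC)C(C2=O)C(C)(C)C=C | intermediate
10 | 7-methoxy-3-(methoxymethoxy)-2-[4-(methoxymethoxy)phenyl]-8-(3-methylbut-2-enyl)-8H-chromene-4,5-dione (racemic; not isolated) | COCOc1ccc(cc1)C1=C(OCOC)C(=O)C2=C(O1)C(CC=C(C)C)C(OC)=CC2=O | intermediate
11 | 5-hydroxy-7-methoxy-3-(methoxymethoxy)-2-[4-(methoxymethoxy)phenyl]-8-(3-methylbut-2-enyl)-4H-chromen-4-one | COCOc1ccc(cc1)-c1oc2c(CC=C(C)C)c(OC)cc(O)c2c(=O)c1OCOC | intermediate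
12 | isoanhydroicaritin | COc1cc(O)c2c(=O)c(O)c(-c3ccc(O)cc3)oc2c1CC=C(C)C | target

Total step count: 6
Longest linear sequence: 6 (1 → 3 → 5 → 7 → 8 → 11 → 12)

**Steps most likely to fail**

Step 5. The process at risk is enolisation of dienone 9 before the Cope shift (arrest at the 6-(1,1-dimethylallyl) isomer), or Lewis-acid ionisation of the allylic C–O bond with loss of the prenyl group. The fallback forms the C–prenyl bond before ring C and controls the ring closure by steric differentiation of the two phenols. It sets out from 1: C-alkylation with 2 (10% aq. KOH, 0 °C; C3 and C5 of 1 are equivalent, so only one mono-C-prenyl isomer can form) should give the C-prenyl ketone F1. The phenol not flanked by the prenyl group is the less hindered one and is protected with MOMCl (1 equiv)/i-Pr2NEt to give the mono-MOM ether F2. Claisen–Schmidt condensation with 4 gives the chalcone F3. Algar–Flynn–Oyamada oxidation then closes ring C through the only free phenol, which is the one next to the prenyl group, and should give the 8-prenyl flavonol F5 by way of the trans-dihydroflavonol F4 (not isolated). HCl/MeOH removes both MOM groups and the route is rejoined at the target 12.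

Step 3. The process at risk is 5-exo attack of the phenoxide at the α-carbon (aurone formation, promoted by the 6'-alkoxy group), or oxidative degradation of the flavonol by alkaline peroxide. The fallback separates ring closure from C3 oxygenation. It sets out from 5: oxa-Michael cyclisation (NaOAc, EtOH, reflux) gives the racemic flavanone F6, and dehydrogenation with IBX (DMSO, 80 °C) gives the flavone F7. Deprotonation at C3 (LDA, THF, −78 °C) and trapping with B(OMe)3 gives the C3 dimethyl boronate F8 (not isolated), which is oxidised with NaBO3·4H2O (THF/H2O, rt) to flavonol 7, where the route is rejoined.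

Step 1. The process at risk is a second O-alkylation or C-alkylation of the ambident phenoxide, giving a mixture. The fallback desymmetrises ring A by heterocyclisation instead of by mono-alkylation. It sets out from 1 and 4: Claisen–Schmidt condensation (KOH, EtOH) gives the 2',6'-dihydroxychalcone F9, which is cyclised (NaOAc, EtOH, reflux) to the racemic 5-hydroxyflavanone F10; ring A is symmetric at this stage, so either phenol gives the same product. The single remaining phenol is etherified under Mitsunobu conditions (3-methylbut-2-en-1-ol, PPh3, DIAD, THF, 0 °C) to the flavanone F6 already described. Ring opening by E1cB (KOH, EtOH, rt) then gives chalcone 5, where the route is rejoined.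

**Further compounds**
F1 | step 5 | 1-[2,6-dihydroxy-4-methoxy-3-(3-methylbut-2-enyl)phenyl]ethanone | CC(=O)c1c(O)cc(OC)c(CC=C(C)C)c1O
F2 | step 5 | 1-[2-hydroxy-4-methoxy-6-(methoxymethoxy)-3-(3-methylbut-2-enyl)phenyl]ethanone | CC(=O)c1c(OCOC)cc(OC)c(CC=C(C)C)c1O
F3 | step 5 | (E)-1-[2-hydroxy-4-methoxy-6-(methoxymethoxy)-3-(3-methylbut-2-enyl)phenyl]-3-[4-(methoxymethoxy)phenyl]prop-2-en-1-one | COCOc1ccc(/C=C/C(=O)c2c(OCOC)cc(OC)c(CC=C(C)C)c2O)cc1
F4 | step 5 | trans-3-hydroxy-7-methoxy-5-(methoxymethoxy)-2-[4-(methoxymethoxy)phenyl]-8-(3-methylbut-2-enyl)chroman-4-one (racemic; 2R,3R enantiomer drawn; not isolated) | COCOc1ccc(cc1)[C@@H]1[C@H](C(=O)c2c(OCOC)cc(OC)c(CC=C(C)C)c2O1)O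
F5 | step 5 | 3-hydroxy-7-methoxy-5-(methoxymethoxy)-2-[4-(methoxymethoxy)phenyl]-8-(3-methylbut-2-enyl)-4H-chromen-4-one | COCOc1ccc(cc1)-c1oc2c(CC=C(C)C)c(OC)cc(OCOC)c2c(=O)c1O
F6 | step 3 | 7-methoxy-2-[4-(methoxymethoxy)phenyl]-5-(3-methylbut-2-enyloxy)chroman-4-one (racemic) | COCOc1ccc(cc1)C1CC(=O)c2c(OCC=C(C)C)cc(OC)cc2O1
F7 | step 3 | 7-methoxy-2-[4-(methoxymethoxy)phenyl]-5-(3-methylbut-2-enyloxy)-4H-chromen-4-one | COCOc1ccc(cc1)-c1cc(=O)c2c(OCC=C(C)C)cc(OC)cc2o1
F8 | step 3 | dimethyl {7-methoxy-2-[4-(methoxymethoxy)phenyl]-5-(3-methylbut-2-enyloxy)-4-oxo-4H-chromen-3-yl}boronate (not isolated) | COCOc1ccc(cc1)-c1oc2cc(OC)cc(OCC=C(C)C)c2c(=O)c1B(OC)OC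
F9 | step 1 | (E)-1-(2,6-dihydroxy-4-methoxyphenyl)-3-[4-(methoxymethoxy)phenyl]prop-2-en-1-one | COCOc1ccc(/C=C/C(=O)c2c(O)cc(OC)cc2O)cc1
F10 | step 1 | 5-hydroxy-7-methoxy-2-[4-(methoxymethoxy)phenyl]chroman-4-one (racemic) | COCOc1ccc(cc1)C1CC(=O)c2c(O)cc(OC)cc2O1
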